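The target's ether oxygen joins C5 and C10 on opposite faces of the C1–C10 carbocycle. Ring A (O, C10, C1–C5) and ring B (O, C5–C10) therefore form an inside–outside 11-oxabicyclo[4.4.1]undecane, which is a trans-decalin (C5–C10 bond, 10-methyl anti to the fourth C5 substituent) with one oxygen inserted into the fusion bond.
32 ⇐ 3-ol 30 ⇐ bridgehead C5 acylal 28, where H5 comes from a silane tethered on O3 ⇐ Criegee rearrangement of the trans-decalin C5 p-nitroperbenzoate 27, which makes O–C10, breaks C5–C10 and forms rings A and B together.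
27 ⇐ 5α-hydroperoxy-6β,12-olide 24 ⇐ 5β,6β-epoxy acid 22 (bromolactonisation, base, then H2O2, each opening trans-diaxial) ⇐ Δ5(6)-decalin acrylic acid 20.
20 ⇐ C7 allylation, C8 ketone reduction and C4 hydroxymethylation of enone ketal 7 ⇐ Robinson annulation (chiral-imine Michael addition, then aldol) of ketal ketone 1 with but-3-en-2-one.
Order of rings: carbocycle B (present in 1), carbocycle A (step 2), lactone (step 16, re-formed in step 18), oxepanes A and B (step 20).
Key step: step 20

Remark: eudesmane numbering is used for every intermediate, α and β refer to the decalin drawn with the C10 methyl β, and 1 is used as the racemate because step 1 is stereoconvergent.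

Step 1
Reactants: 1 7-methyl-1,4-dioxaspiro[4.5]decan-8-one (racemic); 2 (R)-1-phenylethylamine; 3 but-3-en-2-one
Product: 6 (R)-7-methyl-7-(3-oxobutyl)-1,4-dioxaspiro[4.5]decan-8-one, via ketimine 4 (not isolated), via adduct ketimine 5 (not isolated)
Conditions: 1, 2, TsOH (cat.), toluene, reflux (−H2O); 3, THF, 40 °C; 20% aq AcOH, 25 °C
Reagents that add atoms: water, O
Why: In this chiral-imine asymmetric Michael addition the more substituted secondary enamine tautomer of 4 adds to the enone on the face away from the phenyl group, so both enantiomers of 1 converge on the quaternary C10 centre (methyl β) and hydrolysis returns the amine.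

Step 2
Reactants: 6 (R)-7-methyl-7-(3-oxobutyl)-1,4-dioxaspiro[4.5]decan-8-one
Product: 7 enone ketal (R)-6,6-ethylenedioxy-4a-methyl-4,4a,5,6,7,8-hexahydronaphthalen-2(3H)-one (C3 ketone; C4=C5; C8 ketal; 10β-methyl)
Conditions: NaOMe (0.3 equiv), MeOH, 60 °C
Reagents that add atoms: none
Why: The intramolecular aldol condensation (second half of the Robinson annulation) joins the methyl-ketone carbon C4 to the ring ketone C5 and closes carbocycle A without a new stereocentre.

Step 3
Reactants: 7 enone ketal
Product: 8 β,γ-enone (C3 ketone; 4α-CH2OH, H4 β; C5=C6; C8 ketal)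
Conditions: KOt-Bu (1.0 equiv), THF, 0 °C; monomeric CH2O in THF, −78 °C; AcOH, −78 °C
Reagents that add atoms: formaldehyde, C=O
Why: In this deconjugative α-aldol reaction the thermodynamic 3,5-dienolate reacts at C4 on the α face, anti to the axial C10 methyl, which sets C4 (C15 α, H4 β) and moves the alkene to C5=C6.

Step 4
Reactants: 8 β,γ-enone
Product: 9 3α,15-diol (C5=C6; C8 ketal)
Conditions: LiBH(s-Bu)3 (2.5 equiv), THF, −78 °C
Reagents that add atoms: none
Why: The bulky borohydride attacks the C3 ketone along the equatorial trajectory at a temperature where the β,γ-enone does not conjugate, which gives the axial 3α-alcohol cis to the equatorial C4 substituent.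

Step 5
Reactants: 9 3α,15-diol
Product: 10 15-O-TBDPS 3α-ol (C8 ketal)
Conditions: t-BuPh2SiCl (1.05 equiv), imidazole, CH2Cl2, 0 °C
Reagents that add atoms: tert-butyl(chloro)diphenylsilane, CC(C)(C)[Si](Cl)(c1ccccc1)c1ccccc1
Why: The bulky chlorosilane silylates the primary C15 hydroxyl selectively and leaves the hindered axial 3α-hydroxyl free.

Step 6
Reactants: 10 15-O-TBDPS 3α-ol
Product: 11 C8 ketone (C5=C6; 3α-OH; 15-O-TBDPS)
Conditions: PPTS (cat.), acetone–H2O 10:1, 45 °C
Reagents that add atoms: water, O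
Why: Weak-acid ketal hydrolysis frees the C8 ketone, and the acidity is too low to move the trisubstituted C5=C6 bond into conjugation or to touch the silyl ether.

Step 7
Reactants: 11 C8 ketone
Product: 12 3-O-TES C8 ketone
Conditions: Et3SiOTf, 2,6-lutidine, CH2Cl2, −78 °C
Reagents that add atoms: triethylsilyl trifluoromethanesulfonate, CC[Si](CC)(CC)OS(=O)(=O)C(F)(F)F
Why: The silyl triflate protects the hindered axial hydroxyl at low temperature, and the weak base does not enolise the ketone.

Step 8
Reactants: 12 3-O-TES C8 ketone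
Product: 13 7α-allyl C8 ketone (H7 β; C5=C6)
Conditions: LiN(i-Pr)2 (1.05 equiv), THF, −78 °C; allyl bromide (1.0 equiv), −78 to −20 °C
Reagents that add atoms: allyl bromide, C=CCBr
Why: In this α-alkylation of an extended dienolate C7 is deprotonated (allylic, whereas C9 is neopentyl) and the bromide enters at C7 on the open α face, as reagents do with ring-B 5,7-dienes that carry an angular β-methyl.

Step 9
Reactants: 13 7α-allyl C8 ketone
Product: 14 7β-allyl C8 ketone (H7 α; C5=C6)
Conditions: KOt-Bu (1.0 equiv), THF, 0 °C; added to AcOH–THF, −78 °C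
Reagents that add atoms: none
Why: In this kinetic deconjugative protonation the conjugated dienolate is re-formed under equilibrating conditions and takes the proton at its α-carbon C7 from the same open α face, which turns the allyl group to the β (equatorial) side.

Step 10
Reactants: 14 7β-allyl C8 ketone
Product: 15 8β-alcohol (7β-allyl)
Conditions: LiBH(s-Bu)3, THF, −78 °C
Reagents that add atoms: none
Why: The β face of C8 is closed by the syn-axial C10 methyl, so hydride enters from the α face and gives the axial 8β-alcohol cis to the C7 side chain.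

Step 11
Reactants: 15 8β-alcohol
Product: 16 8β-methacrylate
Conditions: methacrylic anhydride, DMAP, Et3N, CH2Cl2, 25 °C
Reagents that add atoms: methacrylic anhydride, C=C(C)C(=O)OC(=O)C(C)=C
Why: DMAP-catalysed acylation esterifies the only free hydroxyl with retention at C8.

Step 12
Reactants: 16 8β-methacrylate
Product: 17 C12 aldehyde (C7–CH2–CHO)
Conditions: OsO4 (2 mol%), NaIO4 (4 equiv), 2,6-lutidine, dioxane–H2O, 25 °C
Reagents that add atoms: sodium periodate, [Na+].[O-]I(=O)(=O)=O
Why: The Lemieux–Johnson cleavage takes the unhindered monosubstituted alkene in preference to the shielded trisubstituted C5=C6 bond and the electron-poor methacrylate.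

Step 13
Reactants: 17 C12 aldehyde
Product: 18 2-substituted acrolein (C7–C11(=C13H2)–CHO)
Conditions: 37% aq CH2O, pyrrolidine (10 mol%), propionic acid (10 mol%), i-PrOH, 45 °C
Reagents that add atoms: formaldehyde, C=O
Why: The amine-catalysed Mannich-type α-methylenation of the aldehyde installs C13 under conditions that are almost neutral and leave the esters and C7 untouched.

Step 14
Reactants: 18 2-substituted acrolein
Product: 19 acrylic acid (C12 carboxylic acid; 3-O-TES)
Conditions: NaClO2, NaH2PO4, 2-methylbut-2-ene, t-BuOH–H2O, 0 °C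
Reagents that add atoms: sodium chlorite, [Na+].[O-]Cl=O
Why: The Pinnick oxidation converts the enal into the acid without touching alkenes, because the scavenger removes the hypochlorous acid.

Step 15
Reactants: 19 acrylic acid
Product: 20 3α-hydroxy acrylic acid
Conditions: AcOH–THF–H2O 3:1:1, 25 °C
Reagents that add atoms: none
Why: Mild acid solvolysis removes the triethylsilyl ether, and the far more robust TBDPS ether survives.

Step 16
Reactants: 20 3α-hydroxy acrylic acid
Product: 21 5α-bromo-6β,12-olide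
Conditions: NBS (1.05 equiv), THF, 0 °C, dark
Reagents that add atoms: N-bromosuccinimide, O=C1CCC(=O)N1Br
Why: In this bromolactonisation of a cyclohex-2-enylacetic-type acid only the electron-rich C5=C6 bond forms a bromonium ion, and the β side-chain carboxyl opens the α-bromonium ion at C6 in a 5-exo, trans-diaxial (Fürst–Plattner) way, which sets O6 β (cis lactone) and Br 5α.

Step 17
Reactants: 21 5α-bromo-6β,12-olide
Product: 22 5β,6β-epoxy acid
Conditions: LiOH (2.1 equiv), THF–H2O, 0 °C; cold 1 M HCl to pH 4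
Reagents that add atoms: lithium hydroxide, [Li+].[OH-]
Why: Saponification of the activated lactone frees the 6β-alkoxide, which displaces the antiperiplanar 5α-bromide (halohydrin-to-epoxide closure) faster than the hindered methacrylate is attacked or shifted, so the epoxide is fixed on the β face.

Step 18
Reactants: 22 5β,6β-epoxy acid
Product: 24 5α-hydroperoxy-6β,12-olide (3α-OH), via hydroperoxy hydroxy acid 23 (not isolated)
Conditions: anhydrous H2O2 in Et2O (10 equiv), H3PMo12O40 (5 mol%), 25 °C
Reagents that add atoms: hydrogen peroxide, OO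
Why: In the acid-catalysed perhydrolysis H2O2 opens the epoxide at the tertiary C5 from the α face with inversion (trans-diaxial), which sets the 5α-hydroperoxide anti to the C10 methyl, and the freed 6β-hydroxyl closes the cis γ-lactone with the C12 acid.

Step 19
Reactants: 24 5α-hydroperoxy-6β,12-olide; 25 4-nitrobenzoyl chloride
Product: 27 trans-decalin C5 p-nitroperbenzoate (3α-O-SiH(i-Pr)2; 15-O-TBDPS; 8β-methacrylate; 6β,12-olide), via hydroxy perester 26 (not isolated)
Conditions: 25 (1.05 equiv), pyridine, CH2Cl2, −20 °C; i-Pr2SiHCl, imidazole, 0 °C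
Reagents that add atoms: chlorodiisopropylsilane, CC(C)[SiH](Cl)C(C)C
Why: The more acidic and more nucleophilic hydroperoxide oxygen (α-effect) is acylated before the hindered axial 3α-hydroxyl, which is then silylated with the hydridosilane that serves as the hydride tether.

Step 20
Reactants: 27 trans-decalin C5 p-nitroperbenzoate
Product: 28 5-(4-nitrobenzoyloxy)-5,10-epoxy bicycle (bridgehead acylal of the target skeleton)
Conditions: MeCN–CH2Cl2 1:1, solid NaHCO3, 40 °C
Reagents that add atoms: none
Why: In the Criegee rearrangement the O–O bond of 27 ionises with loss of 4-nitrobenzoate while the antiperiplanar C5–C10 bond shifts from C5 to the inner peroxide oxygen, and the bridged C5 oxocarbenium–carboxylate contact ion pair collapses to acylal 28; the closest known case is the rearrangement of 9-decalyl peresters to 1,6-epoxycyclodecyl esters. Rings A and B are not closed end to end, because both six-membered carbocycles are enlarged to oxepanes in the same 1,2-shift by insertion of the oxygen into their shared C5–C10 bond. C10 is set by the suprafacial shift, which keeps the configuration of the migrating carbon (O takes the place of C5 and the methyl is untouched). C5 is set by the ion pair, since the carboxylate leaves anti to C10 and lies over the rear lobe of C5, so least-motion return keeps the shape of the trans-decalin with the oxygen on opposite faces at C5 and C10; this centre is ionised again in step 21, so an error here is not carried on. The step needs C10 to migrate rather than C4 or C6 and heterolysis to outrun homolysis: C10 is fully substituted, C4 is secondary, C6 is deactivated by the lactone oxygen, the nitro group makes the carboxylate a good nucleofuge, and expansion relieves the syn-axial contacts of the C10 methyl with O6 and O8. The Si–H bond cannot reach the rear of the O–O bond, and if it captures the cation directly it gives 29, the intermediate of step 21.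

Step 21
Reactants: 28 bridgehead acylal
Product: 30 5,10-epoxy 3α-ol (H5 installed; 15-O-TBDPS), via silyl 4-nitrobenzoate 29 (not isolated)
Conditions: Me3SiOTf (0.2 equiv), 2,6-di-tert-butyl-4-methylpyridine (0.3 equiv), CH2Cl2 (0.005 M), −78 to −20 °C; HF·pyridine, THF, 0 °C
Reagents that add atoms: none
Why: Proposed new method: catalytic Me3SiOTf re-ionises the acylal, and the Si–H bond held on the 3α-oxygen, which lies on the same face of ring A as the leaving aroyloxy group, passes hydride to C5 through a six-membered transition state (C5, C4, C3, O, Si, H) while the other face of C5 is out of reach, so H5 ends cis to O3 on ring A as in the target and the silicon takes up the carboxylate (29, itself a silyl Lewis acid that carries the chain) before HF frees O3; an external silane would attack the relaxed cation from its open outer face and a 3-acetate would close a dioxanylium ion on the needed face, which is why the tether replaces both; the closest known reaction types are the Lewis-acid-promoted intramolecular hydrosilylation of β-(diisopropylsilyloxy) ketones and the Et3SiH/Me3SiOTf reduction of ketals and acylals.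

Step 22
Reactants: 30 5,10-epoxy 3α-ol
Product: 31 3α-acetate 15-O-TBDPS ether
Conditions: Ac2O, DMAP, pyridine, CH2Cl2, 25 °C
Reagents that add atoms: acetic anhydride, CC(=O)OC(C)=O
Why: DMAP-catalysed acetylation esterifies the only free hydroxyl with retention at C3.

Step 23
Reactants: 31 3α-acetate 15-O-TBDPS ether
Product: 32 target CNP0602302.1
Conditions: HF·pyridine, pyridine, THF, 0 to 25 °C
Reagents that add atoms: none
Why: Buffered acidic fluoride cleaves the primary silyl ether without the basic conditions that would move the 3-acetate to O15 or add to the α-methylene lactone.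

Compound list
1 | 7-methyl-1,4-dioxaspiro[4.5]decan-8-one (racemic) | CC1CC2(CCC1=O)OCCO2 | starting material
2 | (R)-1-phenylethylamine | C[C@@H](N)c1ccccc1 | starting material
3 | but-3-en-2-one | CC(=O)C=C | starting material
4 | ketimine of 1 and 2 | CC1CC2(CCC1=N[C@H](C)c3ccccc3)OCCO2 | intermediate
5 | adduct ketimine (quaternary C10) | C1COC2(O1)C[C@@](C)(CCC(C)=O)C(=N[C@H](C)c3ccccc3)CC2 | intermediate
6 | (R)-7-methyl-7-(3-oxobutyl)-1,4-dioxaspiro[4.5]decan-8-one | C1COC2(O1)C[C@@](C)(CCC(C)=O)C(=O)CC2 | intermediate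
7 | enone ketal | C1COC2(O1)C[C@@]3(C)CCC(=O)C=C3CC2 | intermediate
8 | 4α-hydroxymethyl β,γ-enone ketal | C1COC2(O1)C[C@@]3(C)CCC(=O)[C@@H](CO)C3=CC2 | intermediate
9 | 3α,15-diol ketal | C1COC2(O1)C[C@@]3(C)CC[C@@H](O)[C@@H](CO)C3=CC2 | intermediate
10 | 15-O-TBDPS 3α-ol ketal | C1COC2(O1)C[C@@]3(C)CC[C@@H](O)[C@@H](CO[Si](c4ccccc4)(c5ccccc5)C(C)(C)C)C3=CC2 | intermediate
11 | C8 ketone, 3α-OH | O=C1C[C@@]2(C)CC[C@@H](O)[C@@H](CO[Si](c3ccccc3)(c4ccccc4)C(C)(C)C)C2=CC1 | intermediate
12 | C8 ketone, 3-O-TES | O=C1C[C@@]2(C)CC[C@@H](O[Si](CC)(CC)CC)[C@@H](CO[Si](c3ccccc3)(c4ccccc4)C(C)(C)C)C2=CC1 | intermediate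
13 | 7α-allyl C8 ketone | O=C1C[C@@]2(C)CC[C@@H](O[Si](CC)(CC)CC)[C@@H](CO[Si](c3ccccc3)(c4ccccc4)C(C)(C)C)C2=C[C@H]1CC=C | intermediate
14 | 7β-allyl C8 ketone | O=C1C[C@@]2(C)CC[C@@H](O[Si](CC)(CC)CC)[C@@H](CO[Si](c3ccccc3)(c4ccccc4)C(C)(C)C)C2=C[C@@H]1CC=C | intermediate
15 | 8β-alcohol | O[C@@H]1C[C@@]2(C)CC[C@@H](O[Si](CC)(CC)CC)[C@@H](CO[Si](c3ccccc3)(c4ccccc4)C(C)(C)C)C2=C[C@@H]1CC=C | intermediate
16 | 8β-methacrylate | C=C(C)C(=O)O[C@@H]1C[C@@]2(C)CC[C@@H](O[Si](CC)(CC)CC)[C@@H](CO[Si](c3ccccc3)(c4ccccc4)C(C)(C)C)C2=C[C@@H]1CC=C | intermediate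
17 | C12 aldehyde | C=C(C)C(=O)O[C@@H]1C[C@@]2(C)CC[C@@H](O[Si](CC)(CC)CC)[C@@H](CO[Si](c3ccccc3)(c4ccccc4)C(C)(C)C)C2=C[C@@H]1CC=O | intermediate
18 | 2-substituted acrolein | C=C(C)C(=O)O[C@@H]1C[C@@]2(C)CC[C@@H](O[Si](CC)(CC)CC)[C@@H](CO[Si](c3ccccc3)(c4ccccc4)C(C)(C)C)C2=C[C@@H]1C(=C)C=O | intermediate
19 | acrylic acid, 3-O-TES | C=C(C)C(=O)O[C@@H]1C[C@@]2(C)CC[C@@H](O[Si](CC)(CC)CC)[C@@H](CO[Si](c3ccccc3)(c4ccccc4)C(C)(C)C)C2=C[C@@H]1C(=C)C(=O)O | intermediate
20 | 3α-hydroxy acrylic acid | C=C(C)C(=O)O[C@@H]1C[C@@]2(C)CC[C@@H](O)[C@@H](CO[Si](c3ccccc3)(c4ccccc4)C(C)(C)C)C2=C[C@@H]1C(=C)C(=O)O | intermediate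
21 | 5α-bromo-6β,12-olide | C=C(C)C(=O)O[C@@H]1C[C@@]2(C)CC[C@@H](O)[C@@H](CO[Si](c3ccccc3)(c4ccccc4)C(C)(C)C)[C@]2(Br)[C@@H]2OC(=O)C(=C)[C@@H]21 | intermediate
22 | 5β,6β-epoxy acid | C=C(C)C(=O)O[C@@H]1C[C@@]2(C)CC[C@@H](O)[C@@H](CO[Si](c4ccccc4)(c5ccccc5)C(C)(C)C)[C@]23O[C@@H]3[C@@H]1C(=C)C(=O)O | intermediate
23 | 5α-hydroperoxy-6β-hydroxy acid | C=C(C)C(=O)O[C@@H]1C[C@@]2(C)CC[C@@H](O)[C@@H](CO[Si](c3ccccc3)(c4ccccc4)C(C)(C)C)[C@]2(OO)[C@H](O)[C@@H]1C(=C)C(=O)O | intermediate
24 | 5α-hydroperoxy-6β,12-olide | C=C(C)C(=O)O[C@@H]1C[C@@]2(C)CC[C@@H](O)[C@@H](CO[Si](c3ccccc3)(c4ccccc4)C(C)(C)C)[C@]2(OO)[C@@H]2OC(=O)C(=C)[C@@H]21 | intermediate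
25 | 4-nitrobenzoyl chloride | O=C(Cl)c1ccc(cc1)[N+](=O)[O-] | starting material
26 | 3α-hydroxy C5 p-nitroperbenzoate | C=C(C)C(=O)O[C@@H]1C[C@@]2(C)CC[C@@H](O)[C@@H](CO[Si](c3ccccc3)(c4ccccc4)C(C)(C)C)[C@]2(OOC(=O)c5ccc(cc5)[N+](=O)[O-])[C@@H]2OC(=O)C(=C)[C@@H]21 | intermediate
27 | trans-decalin C5 p-nitroperbenzoate with 3α-O-SiH(i-Pr)2 tether | C=C(C)C(=O)O[C@@H]1C[C@@]2(C)CC[C@@H](O[SiH](C(C)C)C(C)C)[C@@H](CO[Si](c3ccccc3)(c4ccccc4)C(C)(C)C)[C@]2(OOC(=O)c5ccc(cc5)[N+](=O)[O-])[C@@H]2OC(=O)C(=C)[C@@H]21 | intermediate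
28 | 5-(4-nitrobenzoyloxy)-5,10-epoxy bicycle (bridgehead acylal) | C=C(C)C(=O)O[C@@H]1C[C@@]2(C)CC[C@@H](O[SiH](C(C)C)C(C)C)[C@@H](CO[Si](c3ccccc3)(c4ccccc4)C(C)(C)C)[C@@](OC(=O)c5ccc(cc5)[N+](=O)[O-])(O2)[C@@H]2OC(=O)C(=C)[C@@H]21 | intermediate
29 | 5,10-epoxy 3-O-[diisopropyl(4-nitrobenzoyloxy)silyl] ether | C=C(C)C(=O)O[C@@H]1C[C@@]2(C)CC[C@@H](O[Si](OC(=O)c5ccc(cc5)[N+](=O)[O-])(C(C)C)C(C)C)[C@@H](CO[Si](c3ccccc3)(c4ccccc4)C(C)(C)C)[C@@H](O2)[C@@H]2OC(=O)C(=C)[C@@H]21 | intermediate
30 | 5,10-epoxy 3α-ol, 15-O-TBDPS | C=C(C)C(=O)O[C@@H]1C[C@@]2(C)CC[C@@H](O)[C@@H](CO[Si](c3ccccc3)(c4ccccc4)C(C)(C)C)[C@@H](O2)[C@@H]2OC(=O)C(=C)[C@@H]21 | intermediate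
31 | 3α-acetate, 15-O-TBDPS | C=C(C)C(=O)O[C@@H]1C[C@@]2(C)CC[C@@H](OC(C)=O)[C@@H](CO[Si](c3ccccc3)(c4ccccc4)C(C)(C)C)[C@@H](O2)[C@@H]2OC(=O)C(=C)[C@@H]21 | intermediate
32 | CNP0602302.1 | C=C(C)C(=O)O[C@@H]1C[C@@]2(C)CC[C@@H](OC(C)=O)[C@@H](CO)[C@@H](O2)[C@@H]2OC(=O)C(=C)[C@@H]21 | target

Total step count: 23. Longest linear sequence: 23 steps.

Steps most likely to fail

Step 21. Hydride transfer from the tether may be too slow. The bridged cation would then relax and be quenched on its outer face by a second molecule, or it would open to the ketol on work-up.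
The fallback uses known chemistry and makes the C5–O bond by displacement instead of making the C5–H bond by reduction. It sets out from 28 and comes back at 31.
- HF·pyridine with water strips the silane and the aroyl group, and the hemiketal opens to the ten-membered 3α,10-dihydroxy-5-ketone F1.
- Me4NBH(OAc)3 in MeCN–AcOH (Evans–Saksena reduction, hydride carried by O3) should give the 3,5-anti triol F2, whose C5 carbinol has the configuration opposite to that of the target.
- The less hindered 3-hydroxyl is acetylated (Ac2O, pyridine, 0 °C) to the 3-acetate F3.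
- MsCl and Et3N give the 5-mesylate F4.
- Warming with 2,6-lutidine lets the tertiary C10 hydroxyl, still in the configuration set by the Criegee shift, displace the mesylate with inversion (transannular Williamson-type etherification), which gives 31.

Step 20. Heterolysis may be slowed too much by the electron-withdrawing lactone oxygen at C6. O–O homolysis, or loss of the tether by reaction with the peroxide, would then take over.
The fallback gives up the isolable perester and the tether. It sets out from 24 and comes back at 31.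
- (CF3CO)2O and 2,6-lutidine at −40 °C acylate O3 and the hydroperoxide to the bis(trifluoroacetyl) perester F5.
- The much better nucleofuge of F5 should let the same C10 shift run below 0 °C to the bridgehead trifluoroacetate F6.
- Aqueous NaHCO3 cleaves both trifluoroacetates and gives the ketol F1.
- F1 is carried through F2, F3 and F4 as described for step 21, which gives 31.

Step 18. The epoxide may open with loss of a proton to an allylic alcohol, with a 1,2-methyl shift from C10, or with water instead of H2O2. The β-hydroxy hydroperoxide may also fragment before it lactonises.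
The fallback leaves the ionic opening for a radical oxygenation. It sets out from 21 and comes back at 24. With Bu3SnH under air in toluene at 0 °C the tertiary 5α-bromide gives the C5 radical. O2 traps this radical on the α face, anti to the C10 methyl, O6 and O8, and the peroxyl radical takes hydrogen from the stannane. The lactone stays closed throughout, and no new compound is made.

Further compounds
F1 | step 21 | 3α,10-dihydroxy-5-ketone (ten-membered ketol) | C=C(C)C(=O)O[C@@H]1C[C@@](O)(C)CC[C@@H](O)[C@@H](CO[Si](c3ccccc3)(c4ccccc4)C(C)(C)C)C(=O)[C@@H]2OC(=O)C(=C)[C@@H]21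
F2 | step 21 | 3,5-anti triol (5-epi carbinol) | C=C(C)C(=O)O[C@@H]1C[C@@](O)(C)CC[C@@H](O)[C@@H](CO[Si](c3ccccc3)(c4ccccc4)C(C)(C)C)[C@H](O)[C@@H]2OC(=O)C(=C)[C@@H]21
F3 | step 21 | 3-acetate of F2 | C=C(C)C(=O)O[C@@H]1C[C@@](O)(C)CC[C@@H](OC(C)=O)[C@@H](CO[Si](c3ccccc3)(c4ccccc4)C(C)(C)C)[C@H](O)[C@@H]2OC(=O)C(=C)[C@@H]21
F4 | step 21 | 5-mesylate of F3 | C=C(C)C(=O)O[C@@H]1C[C@@](O)(C)CC[C@@H](OC(C)=O)[C@@H](CO[Si](c3ccccc3)(c4ccccc4)C(C)(C)C)[C@H](OS(C)(=O)=O)[C@@H]2OC(=O)C(=C)[C@@H]21
F5 | step 20 | bis(trifluoroacetyl) perester | C=C(C)C(=O)O[C@@H]1C[C@@]2(C)CC[C@@H](OC(=O)C(F)(F)F)[C@@H](CO[Si](c3ccccc3)(c4ccccc4)C(C)(C)C)[C@]2(OOC(=O)C(F)(F)F)[C@@H]2OC(=O)C(=C)[C@@H]21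
F6 | step 20 | bridgehead trifluoroacetate | C=C(C)C(=O)O[C@@H]1C[C@@]2(C)CC[C@@H](OC(=O)C(F)(F)F)[C@@H](CO[Si](c3ccccc3)(c4ccccc4)C(C)(C)C)[C@@](OC(=O)C(F)(F)F)(O2)[C@@H]2OC(=O)C(=C)[C@@H]21
F0 | step 18 | none | none
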